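- Per hour, the solution closes a fraction 0.0150 of its gap to saturation, while the substrate draws partner out of it, and in this flask I set those two against each other.

substrate 0.10 M; solid reagent 3.00 equiv; time 5.0 d

    substrate + partner → product, rate k1*[substrate]*[partner]^1.5 (k1 = 0.670 /M^1.5/h)
    solid reagent ⇌ partner, rate k2*(cs2 - [partner]) while solid is left; crystals form when [partner] > cs2 (cs2 = 0.053 M, k2 = 0.0150 /h)

1. how much product there is at 5.0 d, in percent of the substrate charged
2. concentration of partner in solution at 2.5 d, in percent of saturation
3. the change that raises the amount of product at 5.0 d, in percent of the substrate charged most ("none" if none brings more than 2 percentage points) (blue / red / none)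
4. amount of product at 5.0 d, in percent of the substrate charged, after blue

- blue: doubling the dissolution coefficient of step 2, all else as stated
- red: doubling the solubility in step 2, all else as stated

- I fold the givens into N = 1.03, the use of partner by the charged substrate at saturation divided by the dissolution into an empty solution.
- Setting the two rates equal gives the balance level x, as a fraction of saturation, from x(1 + N√x) = 1; two substitutions from 0.5 give 56.1 %, which is 0.0297 M of partner.
- Linearising around that level gives a relaxation time of 30.9 h.
- I replace the rising curve by its level from that time on, so the substrate decays pseudo-first-order and I commit to 26.4 % of product, with partner at 48.1 % of saturation at 2.5 d.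
- One number is not quite enough: N counts the charged substrate, yet by my own figure about a quarter of it has gone by the end.
- Blue halves N to 0.514, and I reckon 37.6 %.
- Red raises N to 1.45 but doubles the scale of the level, and I reckon 53.0 %, so red gains more than blue.
- The forecast gives 24.5 %, 47 %, red and 37.5 % after blue, with partner at a level “where slow dissolution roughly balances its consumption”.
- The flask gives 24.5 % of product, partner at 47.6 % of saturation, red as the best change with 28 percentage points against 13 points for blue, and 37.3 % after blue. At 5.00 d this flask holds 0.0309 M of partner, still made, each step taken net, 1.20 times as fast as it is used. Read at 12.0 d, the same flask has 36 % of its substrate left, so N shrinks to 0.375 and the balance level comes to 0.0397 M, where the reading is 0.0381 M.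

The constants belong to no real substance; the rest is arithmetic.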